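**Numbering used throughout.** Target atoms: ring C1–C6 with C1=C2; C1 carries the exocyclic C7H2–O7; O3, O4, O5 and O6 sit on C3–C6; the benzoates are on O5 and O7. Compounds: **1** bromobenzene; **2** bromo diene diol; **3** its O5-monobenzoate; **4** bromo triol benzoate; **5** hydroxymethyl tetraol benzoate; **6** target.

Remark (assumption): the whole-cell oxidation with the recombinant toluene dioxygenase strain E. coli JM109(pDTG601) is treated as an ordinary preparative step on commercial bromobenzene.

## Analysis of the target

Compound 6 is a C7 cyclitol: one cyclohexene ring (C1–C6, C1=C2) whose alkene carbon C1 carries the benzoyloxymethyl carbon C7, with oxygen on every sp3 ring carbon (free OH on C3, C4 and C6, a benzoate on C5). The four stereocentres C3–C6 are contiguous and all R. O3/O4 are cis, O5/O6 are cis, and the two pairs are trans to each other, which is the C2-symmetric conduritol E pattern, broken only by C7 on C1 and by the acyl group on O5. The feature that invites the strategy is that ring C1–C6 is a benzene ring that has been cis-dihydroxylated twice, once at C5–C6 (the carbons ortho and meta to the substituted carbon C1) and once, on the opposite face, at C3–C4, leaving C1=C2. The sensitive groups are the two benzoates flanked by free hydroxyls (base-promoted acyl migration from O5 to O6 or O4) and the allylic oxygens at C3, C6 and C7 (ionisation, and loss of water or benzoic acid towards arenes). Late steps must therefore be near neutral, and no ester-cleaving reduction can follow benzoylation. The carbon skeleton is trivial, so the difficulty is absolute and relative control of four adjacent carbinol centres and telling five oxygens apart, because O7 and exactly one of the four secondary oxygens (O5) must be acylated.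

## Retrosynthetic reasoning

**6 ⇒ 5 (acyl–O7 bond).** The primary allylic benzoate is cut last. The forward step is the only acylation in the route that can rest on the primary/secondary difference alone, and placing it at the end means no later step can shift or cleave it.

**5 ⇒ 4 (C1–C7 bond).** C7 is cut off as a hydroxymethyl nucleophile, leaving the alkenyl bromide of 4 at C1. Cutting here, rather than carrying a carboxyl carbon from the start, avoids an ester reduction that the O5 benzoate would not survive. The forward step is a neutral palladium-catalysed Stille hydroxymethylation, which tolerates the free hydroxyls and the benzoate.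

**4 ⇒ 3 (C3–O3 and C4–O4 bonds).** Both bonds are cut together, back to the C3=C4 alkene of 3. The forward osmium-catalysed syn-dihydroxylation must choose C3=C4 over C1=C2 and the face opposite O5/O6. The bromine on C1 deactivates and shields C1=C2, and the allylic O5 benzoate with the syn O6 hydroxyl blocks the upper face, so C3 and C4 are relayed from C5 and C6 in one event.

**3 ⇒ 2 (acyl–O5 bond).** The secondary benzoate is cut at the stage of 2 because that is where O5 and O6 differ most. O5 is the unhindered, pseudoequatorial distal hydroxyl; O6 is pseudoaxial and pressed against the C1–Br carbon. Installing the benzoate here also removes any need for a protecting group: O3, O4 and O6 are never protected.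

**2 ⇒ 1 (C5–O5 and C6–O6 bonds, with loss of aromaticity).** The cis-diol of 2 is cut back to 1. The forward step, enzymatic cis-dihydroxylation of 1, has to deliver the ortho/meta diol as a single enantiomer. The (1S,2S) configuration of 2 maps exactly onto C5 and C6 of 6, so the whole absolute configuration of the target comes from this one step on a cheap arene.

## Alternatives that were turned down

Alternative 1: chiral pool from (−)-shikimic acid A1 (the textbook route). The acid A1 already has C3, C4 and C5 of 6 in the correct absolute configuration, so only the C6–O6 bond is disconnected. The forward key step would be allylic C–H hydroxylation at C6 of methyl 5-O-benzoyl-3,4-O-isopropylideneshikimate A2 to the 6-hydroxy ester A3. It was turned down for four reasons.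
- C6–H sits on the carbon next to the α-carbon of an electron-poor enoate, so ene-type oxidants attack it sluggishly, while the oxygen-activated allylic C3–H competes.
- An oxidant would approach anti to the O5 substituent and give the 5,6-trans isomer, so an oxidation/reduction inversion would be added.
- The ester must be reduced to C7H2OH before or in spite of the benzoate, which forces a full protecting-group exchange.
- The result is roughly nine or more steps to add one stereocentre.

Alternative 2: ring-closing metathesis of a sugar-derived diene. The C1=C2 bond is disconnected. The protected acyclic diene A4 carries all four stereocentres from a hexose, and ruthenium-carbene-catalysed ring closure would give the cyclohexene A5. It was turned down for three reasons.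
- The closure itself is sound, but it builds the cheapest feature of the ring (the alkene) at the highest cost.
- The diene A4 needs chain extension at both ends of the sugar, installation of a 1,1-disubstituted alkene and orthogonal protection of five oxygens.
- After closure the protection pattern must be exchanged entirely for two benzoates and three free hydroxyls, giving well over ten steps.

Alternative 3: chemical dearomatisation of benzyl benzoate A6. The ester A6 already contains C1–C7 and the O7 benzoate. A visible-light [4+2] cycloaddition of a triazolinedione arenophile across C2/C5 of the benzyl ring, osmium dihydroxylation of the bicyclic alkene and cycloreversion would give the diene diol A7 with O3 and O4 in place. It was turned down for three reasons.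
- The diene diol A7 is formed as a racemate, with no element for absolute control, so a resolution would be needed.
- The second dihydroxylation would have to choose the disubstituted C5=C6 alkene over the more electron-rich trisubstituted C1=C2 alkene, which has no deactivating substituent.
- The benzoyl ring is a second possible site for the arenophile.

Key step: step 1

## Route

Step 1
Reactants: 1 bromobenzene
Product: 2 (1S,2S)-3-bromocyclohexa-3,5-diene-1,2-diol
Conditions: recombinant E. coli JM109(pDTG601) whole cells (toluene dioxygenase), glucose-fed aerobic fermentation, pH 6.8, 35 °C, slow feed of 1; EtOAc extraction at pH ≥ 7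
Reagents that add atoms: dioxygen, O=O
Why: Arene cis-dihydroxylation by toluene dioxygenase, a non-haem iron dioxygenase: dioxygen is activated at the mononuclear iron site with two electrons relayed from NADH, and both oxygen atoms are delivered to one face of the C2–C3 bond of 1 (future C6 and C5 of 6); the host lacks the diol dehydrogenase, so 2 is not rearomatised to a catechol and accumulates. The closest known reaction type is this very transformation, the whole-cell dihydroxylation of monohalobenzenes. No ring is closed; the benzene ring itself becomes ring C1–C6 of the target, with the diene C1=C2–C3=C4 left for the next oxygenation. Both new stereocentres (C5 and C6) are set by the enzyme pocket, cis to each other and as the single (1S,2S) enantiomer, which is the absolute configuration of C5 and C6 in 6. The step needs regioselectivity for the ortho and meta carbons (not meta/para, not ipso) and enantioface selectivity; both are secured by the bromine atom, which the active site places as the large substituent next to the oxidised bond. The same bromine later shields C1=C2 from OsO4 and is the handle for C7, so nothing installed here is wasted.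

Step 2
Reactants: 2 (1S,2S)-3-bromocyclohexa-3,5-diene-1,2-diol
Product: 3 (1S,6S)-5-bromo-6-hydroxycyclohexa-2,4-dien-1-yl benzoate
Conditions: BzCl (1.05 equiv), pyridine (3 equiv), CH2Cl2, −40 to −20 °C
Reagents that add atoms: benzoyl chloride, O=C(Cl)c1ccccc1
Why: Kinetic monoacylation of a cis-1,2-diol; the distal hydroxyl (future O5) is pseudoequatorial and unhindered, whereas the proximal hydroxyl (future O6) is pseudoaxial and flanked by the C–Br carbon (allylic 1,2-strain), the same bias that directs bulky silyl chlorides to the distal oxygen of such diene diols. No stereocentre is touched.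

Step 3
Reactants: 3 (1S,6S)-5-bromo-6-hydroxycyclohexa-2,4-dien-1-yl benzoate
Product: 4 (1S,2S,5R,6R)-3-bromo-2,5,6-trihydroxycyclohex-3-en-1-yl benzoate
Conditions: OsO4 (2 mol %), N-methylmorpholine N-oxide (1.3 equiv), acetone–H2O (5:1), 0 °C to rt
Reagents that add atoms: osmium tetroxide, O=[Os](=O)(=O)=O; N-methylmorpholine N-oxide, C[N+]1([O-])CCOCC1; water, O
Why: Upjohn syn-dihydroxylation; OsO4 takes the electron-richer disubstituted C3=C4 alkene and leaves the bromo-substituted C1=C2 alkene, and it adds anti to the allylic O5 benzoate and the syn pseudoaxial O6 hydroxyl, the usual sense of osmylation next to an allylic oxygen. C3 and C4 are thus set cis to each other and trans to O5/O6 by substrate control. OsO4 carries both oxygen atoms onto carbon and is regenerated by the N-oxide and water.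

Step 4
Reactants: 4 (1S,2S,5R,6R)-3-bromo-2,5,6-trihydroxycyclohex-3-en-1-yl benzoate
Product: 5 (1R,2R,5R,6R)-2,5,6-trihydroxy-3-(hydroxymethyl)cyclohex-3-en-1-yl benzoate
Conditions: Bu3SnCH2OH (1.5 equiv), Pd(PPh3)4 (8 mol %), 1,4-dioxane, 95 °C
Reagents that add atoms: (tributylstannyl)methanol, CCCC[Sn](CCCC)(CCCC)CO
Why: Stille cross-coupling: oxidative addition of the alkenyl C1–Br bond to zerovalent palladium, transfer of the hydroxymethyl group from tin (favoured over butyl by the α-oxygen) and reductive elimination form the C1–C7 bond. The conditions are neutral, so the free hydroxyls and the O5 benzoate are tolerated and no stereocentre is affected.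

Step 5
Reactants: 5 (1R,2R,5R,6R)-2,5,6-trihydroxy-3-(hydroxymethyl)cyclohex-3-en-1-yl benzoate
Product: 6 [(3R,4R,5R,6R)-5-(benzoyloxy)-3,4,6-trihydroxycyclohex-1-en-1-yl]methyl benzoate
Conditions: BzCl (1.05 equiv), 2,4,6-collidine, CH2Cl2–MeCN, −40 °C
Reagents that add atoms: benzoyl chloride, O=C(Cl)c1ccccc1
Why: Primary-selective acylation with an acid chloride and a hindered pyridine base at low temperature; the primary allylic O7 hydroxyl should react well ahead of the three secondary hydroxyls, each of which is flanked by ring substituents. The weak, hindered base and low temperature keep the O5 benzoate from migrating.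

## Compound list

1 | bromobenzene | Brc1ccccc1 | starting material
2 | (1S,2S)-3-bromocyclohexa-3,5-diene-1,2-diol | BrC1=CC=C[C@H](O)[C@@H]1O | intermediate
3 | (1S,6S)-5-bromo-6-hydroxycyclohexa-2,4-dien-1-yl benzoate | BrC1=CC=C[C@H](OC(=O)c2ccccc2)[C@@H]1O | intermediate
4 | (1S,2S,5R,6R)-3-bromo-2,5,6-trihydroxycyclohex-3-en-1-yl benzoate | BrC1=C[C@@H](O)[C@@H](O)[C@H](OC(=O)c2ccccc2)[C@@H]1O | intermediate
5 | (1R,2R,5R,6R)-2,5,6-trihydroxy-3-(hydroxymethyl)cyclohex-3-en-1-yl benzoate | OCC1=C[C@@H](O)[C@@H](O)[C@H](OC(=O)c2ccccc2)[C@@H]1O | intermediate
6 | [(3R,4R,5R,6R)-5-(benzoyloxy)-3,4,6-trihydroxycyclohex-1-en-1-yl]methyl benzoate | O=C(OCC1=C[C@@H](O)[C@@H](O)[C@H](OC(=O)c2ccccc2)[C@@H]1O)c1ccccc1 | target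

## Step count and risk

Total steps: 5. Longest linear sequence: 5 (fully linear, no protecting groups).

**Step 1 (key step).** The selectivity is not in doubt. The likely failures are low productivity of the fermentation (substrate toxicity, oxygen limitation) and acid-catalysed dehydration of the diene diol back to an arene during extraction and concentration. The fallback sets out from 1 and comes back to the route at 4; it replaces the enzyme by a chemical dearomatisation. Visible-light [4+2] cycloaddition of 1 with 4-methyl-1,2,4-triazoline-3,5-dione at −78 °C in CH2Cl2, followed by OsO4/N-methylmorpholine N-oxide dihydroxylation of the unsubstituted bicyclic alkene anti to the urazole, should give the racemic bicyclic urazole diol F1. 2,2-Dimethoxypropane with p-toluenesulfonic acid should convert it into its acetonide F2. Urazole hydrolysis (KOH, i-PrOH, heat) and oxidation of the resulting cyclic hydrazine (CuCl2, air) release N2 by cycloreversion and should give the diene acetonide F3, whose diol sits on C3/C4 of the target. OsO4/N-methylmorpholine N-oxide on the non-brominated C5=C6 alkene, anti to the acetonide, should give the acetonide diol F4. Benzoylation of the equatorial O5 hydroxyl (BzCl, pyridine, −40 °C) should give the acetonide benzoate F5. Aqueous CF3CO2H should then give racemic 4, and separation of the enantiomers by preparative chromatography on a chiral stationary phase returns to 4.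

**Step 2.** The likely failures are incomplete discrimination between the distal and proximal hydroxyls, over-acylation to the dibenzoate, base-promoted migration of the benzoyl group from O5 to O6, and loss of benzoic acid with rearomatisation if the mixture warms or turns acidic. The fallback sets out from 2 and comes back at 3; it is a protecting-group relay built on the distal-selective silylation that is established for these diols. t-BuMe2SiCl, imidazole, DMF at −10 °C should give the distal silyl ether F6. Levulinic acid, N,N′-diisopropylcarbodiimide and catalytic 4-(dimethylamino)pyridine should give the proximal levulinate F7. HF·pyridine in THF at 0 °C should give the distal alcohol F8. BzCl/pyridine should give the benzoate levulinate F9. Hydrazine acetate in pyridine–AcOH removes the levulinate and returns 3.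

**Step 4.** The likely failures are slow oxidative addition and transmetalation at a hindered alkenyl bromide next to a free hydroxyl, competing protodebromination or butyl transfer, and thermal acyl migration during prolonged heating. The fallback sets out from 4 and comes back at 5; C7 is introduced as carbon monoxide. Palladium-catalysed formylation (CO, Bu3SnH added slowly, Pd(PPh3)4, THF, 50 °C) should give the enal F10. Luche reduction (NaBH4, CeCl3·7H2O, MeOH, −78 °C) reduces the aldehyde without touching the benzoate and gives 5.

**Step 5.** The likely failures are competing acylation of a secondary hydroxyl (the allylic O3 first) and base-induced migration of the O5 benzoate, giving regioisomeric di- and tribenzoates that are hard to separate. The fallback sets out from 4 and comes back at 6; it makes O7 the only free hydroxyl. Et3SiOTf, 2,6-lutidine, CH2Cl2 should give the tris(triethylsilyl) ether F11. Stille hydroxymethylation as in step 4 should give the primary alcohol F12. BzCl, pyridine and catalytic 4-(dimethylamino)pyridine should give the dibenzoate F13. HF·pyridine in THF/pyridine at 0 °C removes the three silyl groups under acidic, non-migrating conditions and gives 6.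

## Further compounds

F1 | step 1 | racemic 5-bromo-7,8-dihydroxy-2,3-diazabicyclo[2.2.2]oct-5-ene-2,3-dicarboxylic N-methylimide, hydroxyls anti to the urazole (enantiomer drawn leads to 4) | C1=C(Br)[C@H]2[C@@H](O)[C@@H](O)[C@@H]1N3C(=O)N(C)C(=O)N23
F2 | step 1 | 7,8-O-isopropylidene acetal (acetonide) of F1, racemic | C1=C(Br)[C@H]2[C@H]4OC(C)(C)O[C@H]4[C@@H]1N3C(=O)N(C)C(=O)N23
F3 | step 1 | rac-(3aR,7aS)-5-bromo-2,2-dimethyl-3a,7a-dihydro-1,3-benzodioxole | BrC1=C[C@H]2OC(C)(C)O[C@H]2C=C1
F4 | step 1 | racemic 1-bromo-3,4-O-isopropylidenecyclohex-1-ene-3,4,5,6-tetrol with the relative configuration of 4 (target numbering) | BrC1=C[C@H]2OC(C)(C)O[C@H]2[C@H](O)[C@@H]1O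
F5 | step 1 | racemic 3,4-O-isopropylidene derivative of 4 (target numbering) | BrC1=C[C@H]2OC(C)(C)O[C@H]2[C@H](OC(=O)c3ccccc3)[C@@H]1O
F6 | step 2 | (1S,6S)-2-bromo-6-(tert-butyldimethylsilyloxy)cyclohexa-2,4-dien-1-ol | BrC1=CC=C[C@H](O[Si](C)(C)C(C)(C)C)[C@@H]1O
F7 | step 2 | (1S,6S)-2-bromo-6-(tert-butyldimethylsilyloxy)cyclohexa-2,4-dien-1-yl 4-oxopentanoate | BrC1=CC=C[C@H](O[Si](C)(C)C(C)(C)C)[C@@H]1OC(=O)CCC(C)=O
F8 | step 2 | (1S,6S)-2-bromo-6-hydroxycyclohexa-2,4-dien-1-yl 4-oxopentanoate | BrC1=CC=C[C@H](O)[C@@H]1OC(=O)CCC(C)=O
F9 | step 2 | (1S,6S)-5-bromo-6-(4-oxopentanoyloxy)cyclohexa-2,4-dien-1-yl benzoate | BrC1=CC=C[C@H](OC(=O)c2ccccc2)[C@@H]1OC(=O)CCC(C)=O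
F10 | step 4 | (1R,2R,5R,6R)-3-formyl-2,5,6-trihydroxycyclohex-3-en-1-yl benzoate | O=CC1=C[C@@H](O)[C@@H](O)[C@H](OC(=O)c2ccccc2)[C@@H]1O
F11 | step 5 | O3,O4,O6-tris(triethylsilyl) ether of 4 (target numbering) | BrC1=C[C@@H](O[Si](CC)(CC)CC)[C@@H](O[Si](CC)(CC)CC)[C@H](OC(=O)c2ccccc2)[C@@H]1O[Si](CC)(CC)CC
F12 | step 5 | O3,O4,O6-tris(triethylsilyl) ether of 5 (target numbering) | OCC1=C[C@@H](O[Si](CC)(CC)CC)[C@@H](O[Si](CC)(CC)CC)[C@H](OC(=O)c2ccccc2)[C@@H]1O[Si](CC)(CC)CC
F13 | step 5 | O3,O4,O6-tris(triethylsilyl) ether of 6 | O=C(OCC1=C[C@@H](O[Si](CC)(CC)CC)[C@@H](O[Si](CC)(CC)CC)[C@H](OC(=O)c2ccccc2)[C@@H]1O[Si](CC)(CC)CC)c1ccccc1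
A1 | alternative 1 | (−)-shikimic acid | OC(=O)C1=C[C@@H](O)[C@@H](O)[C@H](O)C1
A2 | alternative 1 | methyl 5-O-benzoyl-3,4-O-isopropylideneshikimate | COC(=O)C1=C[C@@H]2[C@@H](OC(C)(C)O2)[C@H](OC(=O)c3ccccc3)C1
A3 | alternative 1 | 6-hydroxy derivative of A2 with O6 cis to O5 | COC(=O)C1=C[C@@H]2[C@@H](OC(C)(C)O2)[C@H](OC(=O)c3ccccc3)[C@@H]1O
A4 | alternative 2 | 2-(benzyloxymethyl)-3,4:5,6-di-O-isopropylideneocta-1,7-diene-3,4,5,6-tetrol with the configuration of C6, C5, C4, C3 of 6 | C=C[C@H]1OC(C)(C)O[C@H]1[C@@H]1OC(C)(C)O[C@@H]1C(=C)COCc1ccccc1
A5 | alternative 2 | 1-(benzyloxymethyl)-3,4:5,6-di-O-isopropylidenecyclohex-1-ene-3,4,5,6-tetrol with the configuration of 6 | c1ccccc1COCC1=C[C@H]2OC(C)(C)O[C@H]2[C@@H]2OC(C)(C)O[C@H]12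
A6 | alternative 3 | benzyl benzoate | O=C(OCc1ccccc1)c1ccccc1
A7 | alternative 3 | racemic (cis-3,4-dihydroxycyclohexa-1,5-dien-1-yl)methyl benzoate (one enantiomer drawn) | O=C(OCC1=C[C@@H](O)[C@@H](O)C=C1)c1ccccc1
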